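The earlier runs and the new flask come from a simulation from invented constants; scatter was added.

**Capture odds.** Fold the competition into one number, I told myself.

| setting | alpha | zeta | grey | blue |
|---|---|---|---|---|
| starting material | 0.83 M | 0.83 M | 0.83 M | 0.83 M |
| first nucleophile | 0.78 equiv | 1.9 equiv | 1.30 equiv | 2.60 equiv |
| second nucleophile | 1 equiv (in portions, 3) | 1 equiv (in portions, 3) | 1.00 equiv (in portions, 3) | 1.00 equiv |
| temperature | 25 °C | 40 °C | 40 °C | 40 °C |
| remark | run made earlier; portions every 30 min | run made earlier; portions every 30 min | the portions of second nucleophile follow each other after 30 min, the first at the start | everything together at the start |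
| time |  |  | 10 h | 10 h |

- alpha (time / h: target / %, other capture product / %, side product A / %): 0.833: 4, 43, 4; 2.00: 5, 72, 3; 3.00: 6, 81, 2; 5.00: 3, 91, 0; 10.0: 4, 90, 1
- zeta (time / h: target / %, other capture product / %, side product A / %): 1.00: 45, 49, 0; 2.00: 42, 52, 2; 3.00: 46, 55, 2; 4.00: 46, 46, 6; 5.00: 46, 48, 1

(readings scatter by 2 percentage points)

1. the flask that ends with the higher share of target in all that became target or other capture product or side product A or side product B, or "neither" when 2 percentage points or less lies between them (grey / blue / neither)
2. share of target in all that became target or other capture product or side product A or side product B, grey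
3. share of target in all that became target or other capture product or side product A or side product B, blue

- percent here means starting material units held: one side product A counts as two

I supposed that both nucleophiles competed for what the starting material became. In alpha, at 10.0 h, target stood at 4% beside 90% of other capture product. Integrating that competition gave a selectivity factor of 44.9 for the second nucleophile, a rough reading from 25 °C with 2 percentage points of scatter.

**The number.** I defined β, the competition number, as first-nucleophile equivalents over the selectivity factor times second-nucleophile equivalents: 0.0579 for blue. With both nucleophiles present throughout, target = β·ln(1/target). Small β gives target near β·ln(1/β), and repeated substitution converged on 12.2%.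

**One number tested.** Zeta's β of 0.0423 gave 9.84%, yet zeta read 46%. It already held 94.0% as the two products at 1.00 h, so I judged that at 40 °C the portions left gaps. So I kept the number for blue, where everything goes in together, and not for portioned flasks. I placed grey, dosed like zeta, slightly below 46%, and so chose grey.

**The forecast.** It said grey, with 33% for grey and 17% for blue, holding that “each portion mainly consumes whatever is present”. My grey stood higher and my blue lower.

**The flasks.** Grey gave 43.4% and blue 13.4%, so grey won.

    first nucleophile + intermediate → target (k = 0.00450 M⁻¹ s⁻¹, Ea = 57.0 kJ mol⁻¹)
    second nucleophile + intermediate → other capture product (k = 0.160 M⁻¹ s⁻¹, Ea = 40.0 kJ mol⁻¹)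
    intermediate → side product B (k = 7.30 × 10⁻⁶ s⁻¹, Ea = 100 kJ mol⁻¹)
    starting material → intermediate (k = 9.80 × 10⁻⁴ s⁻¹, Ea = 84.0 kJ mol⁻¹)
    starting material + target → side product A (k = 1.00 × 10⁻⁴ M⁻¹ s⁻¹, Ea = 64.0 kJ mol⁻¹)
    (constants at 40 °C)

In blue, capture by the second nucleophile reached the midpoint of its turnover at 0.183 h, while the intermediate was being made, whose midpoint came at 0.196 h. Target's midpoint came later, at 0.334 h, and 14% of the charged second nucleophile remained at the end.

In the neighbour of blue charged with 1.00 equiv of first nucleophile, β falls to 0.0223, which gives 6.20%. The flask gave 6.91%.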